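**Retrosynthetic overview**

1. The phenol is unveiled last from its methyl ether. The aryl ketone comes from a carbinol made by aldol union of ring C (the cyclohexene, at C1') with 4,6-dimethoxybenzofuran-7-carbaldehyde (rings A and B).
2. The prenyl group at C2' comes from Wittig olefination of a C2'–CH2CHO unit delivered by Claisen rearrangement of a C4' vinyl ether (chirality transfer C4'→C2', alkene returned to C3'=C4'). The C4' alcohol comes from epoxidation and Wharton transposition of (5R)-2-methyl-5-phenylcyclohex-2-enone, whose ketone carbon is C2'.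
3. Key disconnection of ring C: C5'–C6' (Michael addition) and C3'=C4' (aldol condensation) in one flask, joining acetaldehyde (C4', C5') to tert-butyl 2-benzylidene-3-oxopentanoate (C6', C1', C2', C3' and its methyl); the ester is an activating group lost in the same flask.
4. Enabling feature: with C2' written as a ketone, the ring C segment C2'–C3'(CH3)=C4'–C5'–C6'(Ph) is an α-methyl enone carrying phenyl on the carbon β to the ketone on the other side, which is the retron of a Robinson-type annulation. The C6' centre set there then controls C1' and C2'.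
5. Ring order: ring C first (step 2), then furan ring B onto the commercial arene ring A (step 5); the halves are joined in step 6.

Key step: step 2

Remark: the (S)-configured catalyst in step 2 is chosen by analogy with its additions of acetaldehyde to β-nitrostyrene; if the sense of induction were opposite, the mirror-image catalyst would give the same (R)-enone.

**Route**

Step 1
Reactants: 1 benzaldehyde; 2 tert-butyl 3-oxopentanoate
Product: 3 tert-butyl 2-benzylidene-3-oxopentanoate (E/Z mixture)
Conditions: piperidine (0.1 equiv), AcOH (0.1 equiv), toluene, reflux, Dean–Stark trap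
Reagents that add atoms: none
Why: Knoevenagel condensation of the doubly activated methylene of 2 with a non-enolisable aldehyde is routine, and the E/Z mixture can be used because the later stereocentre is fixed by the catalyst and not by the alkene geometry.

Step 2
Reactants: 3 tert-butyl 2-benzylidene-3-oxopentanoate; 4 acetaldehyde
Product: 7 (5R)-2-methyl-5-phenylcyclohex-2-en-1-one, via Michael adduct 5 (not isolated), via cyclised keto ester 6 (not isolated)
Conditions: (S)-α,α-diphenylprolinol trimethylsilyl ether (20 mol %), PhCO2H (20 mol %), acetaldehyde (5 equiv), 1,4-dioxane, 4 °C; evaporate volatiles; then p-TsOH·H2O (20 mol %), toluene, 80 °C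
Reagents that add atoms: none
Why: The secondary amine condenses with acetaldehyde to an enamine that adds to the benzylic carbon of the doubly activated alkene of 3 (Michael addition, equally describable as an inverse-electron-demand oxa-Diels–Alder reaction followed by hydrolysis), which forms C5'–C6' and gives 5; p-TsOH then enolises the ethyl ketone toward its CH2, this enol adds to the aldehyde, water is lost to give the C3'=C4' bond of 6, and the tert-butyl ester leaves as isobutene and CO2. The closest known reaction types are amine-catalysed Michael additions of aldehydes, acetaldehyde included, to nitroalkenes and alkylidene 1,3-dicarbonyl compounds, and the acid-mediated aldol condensation with decarboxylation of δ-keto aldehyde tert-butyl esters to 5-aryl-2-alkylcyclohex-2-enones, together a Robinson-type annulation. Ring C closes by a 6-(enolendo)-exo-trig aldol addition followed by E1cB dehydration. The C6' stereocentre is set in the C–C bond-forming event by the catalyst, whose diphenyl(silyloxy)methyl group shields one face of the enamine and so selects one prochiral face of the benzylic carbon, largely independently of the E/Z geometry of 3. The step needs cross-addition to win over self-aldolisation of acetaldehyde, which the high electrophilicity of the twice-activated alkene should secure, and ring closure through the ethyl CH2 and not the more acidic C1'–H, which is secured because C1' could only close a four-membered ring.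

Step 3
Reactants: 7 (5R)-2-methyl-5-phenylcyclohex-2-en-1-one
Product: 8 (1R,4R,6R)-1-methyl-4-phenyl-7-oxabicyclo[4.1.0]heptan-2-one
Conditions: 30% aq. H2O2, NaOH (0.2 equiv), MeOH, 0 °C
Reagents that add atoms: hydrogen peroxide, OO
Why: Weitz–Scheffer nucleophilic epoxidation, in which hydroperoxide should add axially to C4' anti to the equatorial phenyl group (as with carvone), so that the epoxide oxygen ends trans to phenyl.

Step 4
Reactants: 9 2-hydroxy-4,6-dimethoxybenzaldehyde; 10 2-bromo-1,1-diethoxyethane
Product: 11 2-(2,2-diethoxyethoxy)-4,6-dimethoxybenzaldehyde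
Conditions: K2CO3 (1.5 equiv), KI (cat.), DMF, 110 °C
Reagents that add atoms: none
Why: Williamson ether synthesis at the only phenol of 9, with iodide exchange speeding the SN2 displacement of the primary bromide.

Step 5
Reactants: 11 2-(2,2-diethoxyethoxy)-4,6-dimethoxybenzaldehyde
Product: 12 4,6-dimethoxy-1-benzofuran-7-carbaldehyde
Conditions: Amberlyst 15, chlorobenzene, 120 °C
Reagents that add atoms: none
Why: Acid-catalysed cyclodehydration (intramolecular Friedel–Crafts-type attack on the oxocarbenium ion, then loss of ethanol) closes furan ring B at the only free position ortho to the ether oxygen, which the flanking methoxy group activates.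

Step 6
Reactants: 8 (1R,4R,6R)-1-methyl-4-phenyl-7-oxabicyclo[4.1.0]heptan-2-one; 12 4,6-dimethoxy-1-benzofuran-7-carbaldehyde
Product: 15 (1R,3R,4R,6R)-3-[(tert-butyldimethylsilyloxy)(4,6-dimethoxy-1-benzofuran-7-yl)methyl]-1-methyl-4-phenyl-7-oxabicyclo[4.1.0]heptan-2-one (both epimers at the silyloxy carbon), via lithium enolate 13 (not isolated), via lithium aldolate 14 (not isolated)
Conditions: LiN(i-Pr)2 (1.1 equiv), THF, −78 °C; 12; then TBSOTf (1.2 equiv), −78 °C → −40 °C
Reagents that add atoms: tert-butyldimethylsilyl trifluoromethanesulfonate, CC(C)(C)[Si](C)(C)OS(=O)(=O)C(F)(F)F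
Why: Directed aldol addition in which only C1' can be deprotonated (the other α-carbon is the quaternary epoxide carbon), the aldehyde should approach the enolate anti to the adjacent phenyl group so that the C1' substituent is trans to phenyl, and silylation of the aldolate in the flask forestalls retro-aldol; the carbinol centre is formed as a mixture that converges on oxidation in step 11.

Step 7
Reactants: 15 (1R,3R,4R,6R)-3-[(tert-butyldimethylsilyloxy)(4,6-dimethoxy-1-benzofuran-7-yl)methyl]-1-methyl-4-phenyl-7-oxabicyclo[4.1.0]heptan-2-one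
Product: 17 (1R,4R,5R)-4-[(tert-butyldimethylsilyloxy)(4,6-dimethoxy-1-benzofuran-7-yl)methyl]-2-methyl-5-phenylcyclohex-2-en-1-ol, via epoxy hydrazone 16 (not isolated)
Conditions: N2H4·H2O (3 equiv), AcOH (cat.), MeOH, 0 °C → rt
Reagents that add atoms: none
Why: Wharton transposition, in which the α,β-epoxy hydrazone opens to an allylic diazene that loses N2, leaving the oxygen on C4' with its configuration unchanged and the alkene at C2'=C3'.

Step 8
Reactants: 17 (1R,4R,5R)-4-[(tert-butyldimethylsilyloxy)(4,6-dimethoxy-1-benzofuran-7-yl)methyl]-2-methyl-5-phenylcyclohex-2-en-1-ol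
Product: 19 2-{(1S,5R,6R)-6-[(tert-butyldimethylsilyloxy)(4,6-dimethoxy-1-benzofuran-7-yl)methyl]-2-methyl-5-phenylcyclohex-2-en-1-yl}acetaldehyde, via vinyl ether 18 (not isolated)
Conditions: Hg(OAc)2 (0.2 equiv), ethyl vinyl ether (solvent), 35 °C; evaporate; decane, 180 °C, sealed tube
Reagents that add atoms: ethyl vinyl ether, CCOC=C
Why: Transvinylation followed by Claisen [3,3]-sigmatropic rearrangement, in which the pseudoaxial C4'–O bond is exchanged suprafacially for a C2'–C bond, so the CH2CHO group should arrive at C2' on the face the oxygen leaves (cis to the C1' substituent, trans to phenyl) and the C3'=C4' alkene is restored.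

Step 9
Reactants: 19 2-{(1S,5R,6R)-6-[(tert-butyldimethylsilyloxy)(4,6-dimethoxy-1-benzofuran-7-yl)methyl]-2-methyl-5-phenylcyclohex-2-en-1-yl}acetaldehyde
Product: 20 tert-butyl{(4,6-dimethoxy-1-benzofuran-7-yl)[(1R,2S,6R)-3-methyl-2-(3-methylbut-2-en-1-yl)-6-phenylcyclohex-3-en-1-yl]methoxy}dimethylsilane
Conditions: i-PrPPh3I (1.5 equiv), n-BuLi (1.4 equiv), THF, 0 °C; then 19, −78 °C → rt
Reagents that add atoms: isopropyltriphenylphosphonium iodide, CC(C)[P+](c1ccccc1)(c1ccccc1)c1ccccc1.[I-]
Why: Wittig olefination of the unhindered aldehyde with the non-stabilised isopropylidene ylide gives the prenyl alkene, which has no E/Z issue.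

Step 10
Reactants: 20 tert-butyl{(4,6-dimethoxy-1-benzofuran-7-yl)[(1R,2S,6R)-3-methyl-2-(3-methylbut-2-en-1-yl)-6-phenylcyclohex-3-en-1-yl]methoxy}dimethylsilane
Product: 21 (4,6-dimethoxy-1-benzofuran-7-yl)[(1R,2S,6R)-3-methyl-2-(3-methylbut-2-en-1-yl)-6-phenylcyclohex-3-en-1-yl]methanol (both carbinol epimers)
Conditions: Bu4NF (1 M in THF, 2 equiv), THF, rt
Reagents that add atoms: none
Why: Fluoride-mediated desilylation, driven by the strength of the Si–F bond, leaves alkenes, benzofuran and methyl ethers untouched.

Step 11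
Reactants: 21 (4,6-dimethoxy-1-benzofuran-7-yl)[(1R,2S,6R)-3-methyl-2-(3-methylbut-2-en-1-yl)-6-phenylcyclohex-3-en-1-yl]methanol
Product: 22 (4,6-dimethoxy-1-benzofuran-7-yl)[(1R,2S,6R)-3-methyl-2-(3-methylbut-2-en-1-yl)-6-phenylcyclohex-3-en-1-yl]methanone
Conditions: Dess–Martin periodinane (1.3 equiv), CH2Cl2, 0 °C → rt
Reagents that add atoms: none
Why: Dess–Martin oxidation of the secondary benzylic alcohol converges both carbinol epimers on one ketone under near-neutral conditions that should not epimerise C1' or touch the alkenes.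

Step 12
Reactants: 22 (4,6-dimethoxy-1-benzofuran-7-yl)[(1R,2S,6R)-3-methyl-2-(3-methylbut-2-en-1-yl)-6-phenylcyclohex-3-en-1-yl]methanone
Product: 23 (6-hydroxy-4-methoxy-1-benzofuran-7-yl)[(1R,2S,6R)-3-methyl-2-(3-methylbut-2-en-1-yl)-6-phenylcyclohex-3-en-1-yl]methanone (CNP0247234.1)
Conditions: BCl3 (1 M in CH2Cl2, 1.5 equiv), CH2Cl2, −78 °C → −20 °C; then H2O
Reagents that add atoms: none
Why: Lewis acid-mediated aryl methyl ether cleavage, in which chelation of boron between the ketone oxygen and the ortho methoxy group directs cleavage to that methyl only, the para methoxy group and the alkenes being left alone at low temperature.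

**Compound list**

1 | benzaldehyde | O=Cc1ccccc1 | starting material
2 | tert-butyl 3-oxopentanoate | CCC(=O)CC(=O)OC(C)(C)C | starting material
3 | tert-butyl 2-benzylidene-3-oxopentanoate (E/Z mixture) | CCC(=O)C(=Cc1ccccc1)C(=O)OC(C)(C)C | intermediate
4 | acetaldehyde | CC=O | starting material
5 | tert-butyl 3-oxo-2-[(1R)-3-oxo-1-phenylpropyl]pentanoate (C2 epimers, in equilibrium with its cyclic hemiacetal) | CCC(=O)C(C(=O)OC(C)(C)C)[C@@H](CC=O)c1ccccc1 | intermediate
6 | tert-butyl (6R)-3-methyl-2-oxo-6-phenylcyclohex-3-ene-1-carboxylate (C1 epimers) | CC1=CC[C@H](C(C1=O)C(=O)OC(C)(C)C)c1ccccc1 | intermediate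
7 | (5R)-2-methyl-5-phenylcyclohex-2-en-1-one | CC1=CC[C@H](CC1=O)c1ccccc1 | intermediate
8 | (1R,4R,6R)-1-methyl-4-phenyl-7-oxabicyclo[4.1.0]heptan-2-one | C1C(=O)[C@]2(C)O[C@@H]2C[C@H]1c1ccccc1 | intermediate
9 | 2-hydroxy-4,6-dimethoxybenzaldehyde | COc1cc(O)c(C=O)c(OC)c1 | starting material
10 | 2-bromo-1,1-diethoxyethane | CCOC(CBr)OCC | starting material
11 | 2-(2,2-diethoxyethoxy)-4,6-dimethoxybenzaldehyde | CCOC(COc1cc(OC)cc(OC)c1C=O)OCC | intermediate
12 | 4,6-dimethoxy-1-benzofuran-7-carbaldehyde | COc1cc(OC)c(C=O)c2occc12 | intermediate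
13 | lithium enolate of 8 (enolate between C2 and C3, oxygen on C2) | C1=C([O-])[C@]2(C)O[C@@H]2C[C@H]1c1ccccc1.[Li+] | intermediate
14 | lithium aldolate from 13 and 12 (alkoxide of the desilyl form of 15) | COc1cc(OC)c(C([O-])[C@@H]2C(=O)[C@]3(C)O[C@@H]3C[C@H]2c2ccccc2)c2occc12.[Li+] | intermediate
15 | (1R,3R,4R,6R)-3-[(tert-butyldimethylsilyloxy)(4,6-dimethoxy-1-benzofuran-7-yl)methyl]-1-methyl-4-phenyl-7-oxabicyclo[4.1.0]heptan-2-one (both epimers at the silyloxy carbon) | COc1cc(OC)c(C(O[Si](C)(C)C(C)(C)C)[C@@H]2C(=O)[C@]3(C)O[C@@H]3C[C@H]2c2ccccc2)c2occc12 | intermediate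
16 | hydrazone of 15 at the ring ketone | COc1cc(OC)c(C(O[Si](C)(C)C(C)(C)C)[C@@H]2C(=NN)[C@]3(C)O[C@@H]3C[C@H]2c2ccccc2)c2occc12 | intermediate
17 | (1R,4R,5R)-4-[(tert-butyldimethylsilyloxy)(4,6-dimethoxy-1-benzofuran-7-yl)methyl]-2-methyl-5-phenylcyclohex-2-en-1-ol | COc1cc(OC)c(C(O[Si](C)(C)C(C)(C)C)[C@@H]2C=C(C)[C@H](O)C[C@H]2c2ccccc2)c2occc12 | intermediate
18 | O-vinyl ether of 17 | COc1cc(OC)c(C(O[Si](C)(C)C(C)(C)C)[C@@H]2C=C(C)[C@H](OC=C)C[C@H]2c2ccccc2)c2occc12 | intermediate
19 | 2-{(1S,5R,6R)-6-[(tert-butyldimethylsilyloxy)(4,6-dimethoxy-1-benzofuran-7-yl)methyl]-2-methyl-5-phenylcyclohex-2-en-1-yl}acetaldehyde | COc1cc(OC)c(C(O[Si](C)(C)C(C)(C)C)[C@@H]2[C@H](CC=O)C(C)=CC[C@H]2c2ccccc2)c2occc12 | intermediate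
20 | tert-butyl{(4,6-dimethoxy-1-benzofuran-7-yl)[(1R,2S,6R)-3-methyl-2-(3-methylbut-2-en-1-yl)-6-phenylcyclohex-3-en-1-yl]methoxy}dimethylsilane | COc1cc(OC)c(C(O[Si](C)(C)C(C)(C)C)[C@@H]2[C@H](CC=C(C)C)C(C)=CC[C@H]2c2ccccc2)c2occc12 | intermediate
21 | (4,6-dimethoxy-1-benzofuran-7-yl)[(1R,2S,6R)-3-methyl-2-(3-methylbut-2-en-1-yl)-6-phenylcyclohex-3-en-1-yl]methanol (both carbinol epimers) | COc1cc(OC)c(C(O)[C@@H]2[C@H](CC=C(C)C)C(C)=CC[C@H]2c2ccccc2)c2occc12 | intermediate
22 | (4,6-dimethoxy-1-benzofuran-7-yl)[(1R,2S,6R)-3-methyl-2-(3-methylbut-2-en-1-yl)-6-phenylcyclohex-3-en-1-yl]methanone | COc1cc(OC)c(C(=O)[C@@H]2[C@H](CC=C(C)C)C(C)=CC[C@H]2c2ccccc2)c2occc12 | intermediate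
23 | (6-hydroxy-4-methoxy-1-benzofuran-7-yl)[(1R,2S,6R)-3-methyl-2-(3-methylbut-2-en-1-yl)-6-phenylcyclohex-3-en-1-yl]methanone | COc1cc(O)c(C(=O)[C@@H]2[C@H](CC=C(C)C)C(C)=CC[C@H]2c2ccccc2)c2occc12 | target

**Step count and risks**

Total step count: 12. Longest linear sequence: 10 steps (steps 1, 2, 3, 6, 7, 8, 9, 10, 11, 12); the aryl branch (steps 4 and 5) joins at step 6.

The three steps most likely to fail:

Step 2. The enamine addition may be slow enough for self-condensation of acetaldehyde to take over. Enantioselectivity may be eroded by reversible addition to the E/Z mixture of 3. The hemiacetal form of 5 may also dehydrate to a 4H-pyran instead of closing by aldol addition. The fallback sets out from 3 and comes back to the route at 5, and so at 7. An inverse-electron-demand hetero-Diels–Alder reaction of 3 with ethyl vinyl ether is run under a Cu(OTf)2/tert-butyl-bis(oxazoline) catalyst, using the ligand enantiomer that delivers the (4S) product; the ketone oxygen and the benzylidene alkene act as the oxadiene and the 1,3-dicarbonyl unit binds copper in bidentate fashion. This should give tert-butyl (4S)-2-ethoxy-6-ethyl-4-phenyl-3,4-dihydro-2H-pyran-5-carboxylate F1, which already holds the C5'–C6' bond and the C6' configuration. p-TsOH·H2O in wet toluene at 80 °C then hydrolyses the acetal to 5, which closes to 6 and 7 in the same flask as in step 2.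

Step 7. Hydrazone formation at the C2' ketone, which is flanked by the quaternary epoxide carbon and the branched C1', may be slow, so that opening of the epoxide by hydrazine or azine formation competes. The fallback sets out from 15 and comes back at 17. NaBH4 in MeOH at 0 °C reduces the ketone to the epoxy alcohol (1S,3S,4R,6R)-3-[(tert-butyldimethylsilyloxy)(4,6-dimethoxy-1-benzofuran-7-yl)methyl]-1-methyl-4-phenyl-7-oxabicyclo[4.1.0]heptan-2-ol F2 (either C2 epimer). 1,1'-Thiocarbonyldiimidazole with DMAP in CH2Cl2 at 40 °C converts it into the O-(imidazol-1-ylthiocarbonyl) derivative of that epoxy alcohol F3. Bu3SnH and AIBN in toluene at 90 °C then generate the C2' radical, which opens the epoxide by β-scission of the C3'–O bond; the resulting alkoxy radical takes hydrogen from the stannane to give 17 with the C4' configuration unchanged.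

Step 6. The aldol equilibrium with the hindered, electron-rich aldehyde 12 may be unfavourable (retro-aldol before silylation), the silyl triflate may open the epoxide, or facial control at C1' may be incomplete. The fallback sets out from 7 and comes back at 15. The same deprotonation, aldol addition and silylation (LiN(i-Pr)2, THF, −78 °C; 12; TBSOTf) are run on enone 7 itself through its α'-enolate, as in carvone chemistry, to give (5R,6R)-6-[(tert-butyldimethylsilyloxy)(4,6-dimethoxy-1-benzofuran-7-yl)methyl]-2-methyl-5-phenylcyclohex-2-en-1-one F4. Weitz–Scheffer epoxidation of this enone (t-BuOOH, DBU, CH2Cl2, 0 °C) anti to phenyl then gives 15.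

**Further compounds**

F1 | step 2 | tert-butyl (4S)-2-ethoxy-6-ethyl-4-phenyl-3,4-dihydro-2H-pyran-5-carboxylate (acetal carbon as formed) | CCOC1C[C@@H](c2ccccc2)C(C(=O)OC(C)(C)C)=C(CC)O1
F2 | step 7 | (1S,3S,4R,6R)-3-[(tert-butyldimethylsilyloxy)(4,6-dimethoxy-1-benzofuran-7-yl)methyl]-1-methyl-4-phenyl-7-oxabicyclo[4.1.0]heptan-2-ol (either C2 epimer) | COc1cc(OC)c(C(O[Si](C)(C)C(C)(C)C)[C@@H]2C(O)[C@]3(C)O[C@@H]3C[C@H]2c2ccccc2)c2occc12
F3 | step 7 | O-(imidazol-1-ylthiocarbonyl) derivative of F2 | COc1cc(OC)c(C(O[Si](C)(C)C(C)(C)C)[C@@H]2C(OC(=S)n4ccnc4)[C@]3(C)O[C@@H]3C[C@H]2c2ccccc2)c2occc12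
F4 | step 6 | (5R,6R)-6-[(tert-butyldimethylsilyloxy)(4,6-dimethoxy-1-benzofuran-7-yl)methyl]-2-methyl-5-phenylcyclohex-2-en-1-one (both epimers at the silyloxy carbon) | COc1cc(OC)c(C(O[Si](C)(C)C(C)(C)C)[C@@H]2C(=O)C(C)=CC[C@H]2c2ccccc2)c2occc12
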